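**Plan**

- Retrosynthesis: the O8 ester and the silyl ethers are cut last; then C6–C7 and C11–C12 (together with C12–O6) are cut in one stroke, which opens both the cyclohexane and the lactone to an acyclic allenyl aldehyde plus CO; C5–C10 is cut by an Ireland–Claisen retron; C13, C2/C14 and C8–C9 go back to formaldehyde, AlMe3 and a propargylboration.
- Forward: C8–C9, then the E-C1=C10 olefin, then the allene, then the allyl ester, then C5–C10 (chain complete), then the aldehyde; one [2+2+1] event closes the six-membered ring and the lactone; acylation at O8 and desilylation finish.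
- Enabling feature: the α-methylene-γ-butyrolactone O6–C12(=O)–C11(=C13H2)–C7–C6, trans-fused on the C6–C7 bond of the cyclohexane, is the adduct of an aldehyde C6=O, CO and the internal π-bond C7=C11 of a terminal allene; ring atoms C5, C8 and C10 carry equatorial groups and C10 an axial methyl, which steer the closure.
- Stereochemistry: C8 by a chiral phosphoric acid catalyst; C5 and C10 together by a chiral-boron Ireland–Claisen (chair, E-olefin, E(O)-enolate); C6 and C7 together by substrate control in the key step; C2′ from the (R)-Roche ester.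

Key step: step 13

Assumption: elemane numbering (C1–C15, side chain C1′–C4′) is used for atoms; the sense of induction of (S)-TRIP (step 1) and of the (R,R)-diazaborolidine (step 10) is taken from the closest precedents, and the mirror-image catalyst or controller would be used if it proved opposite.

**Route**

Step 1
Reactants: 1 3-(trimethylsilyl)prop-2-ynal; 2 allenylboronic acid pinacol ester
Product: 4 (3S)-1-(trimethylsilyl)hexa-1,5-diyn-3-ol, via pinacol borate ester 3 (not isolated)
Conditions: (S)-TRIP (10 mol%), 4 Å MS, toluene, −20 °C; aq. work-up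
Reagents that add atoms: none
Why: Chiral phosphoric acid-catalysed propargylboration (SE2′ transfer from the allenylboronate through a closed six-membered chair transition state, the catalyst activating the boronate and shielding one aldehyde face) should give the homopropargylic alcohol with C8 set (S) by the catalyst.

Step 2
Reactants: 4 (3S)-1-(trimethylsilyl)hexa-1,5-diyn-3-ol
Product: 5 tert-butyldimethyl{[(3S)-1-(trimethylsilyl)hexa-1,5-diyn-3-yl]oxy}silane
Conditions: TBSCl, imidazole, DMF, rt
Reagents that add atoms: tert-butyldimethylsilyl chloride, CC(C)(C)[Si](C)(C)Cl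
Why: Standard silylation of a secondary alcohol, which touches no stereocentre and gives the ether that later keeps O8 inert in the key step.

Step 3
Reactants: 5 tert-butyldimethyl{[(3S)-1-(trimethylsilyl)hexa-1,5-diyn-3-yl]oxy}silane
Product: 7 (2E,5S)-5-[(tert-butyldimethylsilyl)oxy]-3-methyl-7-(trimethylsilyl)hept-2-en-6-yn-1-ol, via alkenylalane 6 (not isolated)
Conditions: AlMe3, Cp2ZrCl2 (0.25 equiv), CH2Cl2, 0 °C → rt; then (CH2O)n, THF, 0 °C → rt; aq. Rochelle salt
Reagents that add atoms: trimethylaluminium, C[Al](C)C; formaldehyde (as paraformaldehyde), C=O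
Why: Negishi zirconium-catalysed carboalumination adds methyl and aluminium syn across the terminal alkyne with aluminium on the terminal carbon (the silyl-capped internal alkyne reacts far more slowly), and trapping of the alkenylalane with formaldehyde with retention should give the E-trisubstituted allylic alcohol.

Step 4
Reactants: 7 (2E,5S)-5-[(tert-butyldimethylsilyl)oxy]-3-methyl-7-(trimethylsilyl)hept-2-en-6-yn-1-ol
Product: 8 (2E,5S)-5-[(tert-butyldimethylsilyl)oxy]-3-methylhept-2-en-6-yn-1-ol
Conditions: K2CO3 (cat.), MeOH, rt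
Reagents that add atoms: none
Why: Base-catalysed methanolysis cleaves the C(sp)–Si bond selectively, the secondary TBS ether being stable to carbonate in methanol.

Step 5
Reactants: 8 (2E,5S)-5-[(tert-butyldimethylsilyl)oxy]-3-methylhept-2-en-6-yn-1-ol
Product: 10 (2E,5S)-5-[(tert-butyldimethylsilyl)oxy]-3-methylocta-2,6,7-trien-1-ol, via propargylic amine 9 (not isolated)
Conditions: (CH2O)n, CuI (0.5 equiv), Cy2NH, dioxane, reflux
Reagents that add atoms: formaldehyde (as paraformaldehyde), C=O
Why: Crabbé homologation (copper-mediated Mannich coupling of the terminal alkyne, then intramolecular hydride transfer from the amine with loss of imine) should turn the alkyne into the terminal allene without touching C8.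

Step 6
Reactants: 11 itaconic acid 4-methyl ester
Product: 12 methyl 3-(hydroxymethyl)but-3-enoate
Conditions: BH3·SMe2 (1.0 equiv), THF, −10 → 0 °C; MeOH quench
Reagents that add atoms: none
Why: Borane reduces a carboxylic acid (via the acyloxyborane) much faster than an ester, and one equivalent at low temperature should spare the electron-poor 1,1-disubstituted alkene (chemoselective borane reduction).

Step 7
Reactants: 12 methyl 3-(hydroxymethyl)but-3-enoate
Product: 13 methyl 3-({[tert-butyl(diphenyl)silyl]oxy}methyl)but-3-enoate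
Conditions: TBDPSCl, imidazole, CH2Cl2, 0 °C → rt
Reagents that add atoms: tert-butyldiphenylsilyl chloride, CC(C)(C)[Si](Cl)(c1ccccc1)c1ccccc1
Why: Immediate silylation of the primary allylic alcohol prevents lactonisation and installs the robust C15 protecting group.

Step 8
Reactants: 13 methyl 3-({[tert-butyl(diphenyl)silyl]oxy}methyl)but-3-enoate
Product: 14 3-({[tert-butyl(diphenyl)silyl]oxy}methyl)but-3-enoic acid
Conditions: LiOH, THF/H2O, 0 °C; then 1 M HCl
Reagents that add atoms: lithium hydroxide, [Li+].[OH-]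
Why: Saponification at 0 °C is faster than base-induced migration of the β,γ-double bond into conjugation, and the TBDPS ether is stable to hydroxide.

Step 9
Reactants: 10 (2E,5S)-5-[(tert-butyldimethylsilyl)oxy]-3-methylocta-2,6,7-trien-1-ol; 14 3-({[tert-butyl(diphenyl)silyl]oxy}methyl)but-3-enoic acid
Product: 15 (2E,5S)-5-[(tert-butyldimethylsilyl)oxy]-3-methylocta-2,6,7-trien-1-yl 3-({[tert-butyl(diphenyl)silyl]oxy}methyl)but-3-enoate
Conditions: DCC, DMAP (5 mol%), CH2Cl2, 0 °C
Reagents that add atoms: none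
Why: Steglich esterification of a primary allylic alcohol, run cold with little DMAP so that the β,γ-unsaturated acyl group does not slip into conjugation.

Step 10
Reactants: 15 (2E,5S)-5-[(tert-butyldimethylsilyl)oxy]-3-methylocta-2,6,7-trien-1-yl 3-({[tert-butyl(diphenyl)silyl]oxy}methyl)but-3-enoate
Product: 18 (2R,3S,5S)-5-[(tert-butyldimethylsilyl)oxy]-2-(3-{[tert-butyl(diphenyl)silyl]oxy}prop-1-en-2-yl)-3-ethenyl-3-methylocta-6,7-dienoic acid, via boron ketene acetal 16 (not isolated), via acyloxyborane 17 (not isolated)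
Conditions: N,N′-[(1R,2R)-1,2-diphenylethane-1,2-diyl]bis[3,5-bis(trifluoromethyl)benzenesulfonamide] + BBr3 (CH2Cl2, rt; evaporate) to form the bromoborane; then 15, Et3N, toluene–hexane, −78 °C; then −20 → 4 °C; aq. work-up
Reagents that add atoms: none
Why: Enantioselective Ireland–Claisen rearrangement through the chiral boron E(O)-dienolate (soft enolisation at the doubly activated α-CH2) and a chair transition state, in which the E-olefin puts C9 equatorial and the E(O)-geometry puts the 2-propenyl group axial (anti C5/C10 relationship) while the C2-symmetric diazaborolidine selects the enolate face and so the absolute configuration (5R,10S), the closest precedent being the same rearrangement of E-3-methylalk-2-enyl 3-methylbut-3-enoates.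

Step 11
Reactants: 18 (2R,3S,5S)-5-[(tert-butyldimethylsilyl)oxy]-2-(3-{[tert-butyl(diphenyl)silyl]oxy}prop-1-en-2-yl)-3-ethenyl-3-methylocta-6,7-dienoic acid
Product: 19 (2R,3S,5S)-5-[(tert-butyldimethylsilyl)oxy]-2-(3-{[tert-butyl(diphenyl)silyl]oxy}prop-1-en-2-yl)-3-ethenyl-3-methylocta-6,7-dien-1-ol
Conditions: LiAlH4, Et2O, 0 °C → rt
Reagents that add atoms: none
Why: Hydride reduction of the hindered acid to the primary alcohol, in which isolated alkenes and the O-silylated allene (no free hydroxyl to direct hydroalumination) should stay untouched.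

Step 12
Reactants: 19 (2R,3S,5S)-5-[(tert-butyldimethylsilyl)oxy]-2-(3-{[tert-butyl(diphenyl)silyl]oxy}prop-1-en-2-yl)-3-ethenyl-3-methylocta-6,7-dien-1-ol
Product: 20 (2R,3S,5S)-5-[(tert-butyldimethylsilyl)oxy]-2-(3-{[tert-butyl(diphenyl)silyl]oxy}prop-1-en-2-yl)-3-ethenyl-3-methylocta-6,7-dienal
Conditions: Dess–Martin periodinane, NaHCO3, CH2Cl2, 0 °C → rt; used crude
Reagents that add atoms: none
Why: Dess–Martin oxidation under buffered, non-basic conditions should give the β,γ-unsaturated aldehyde without epimerising C5 or moving the double bond into conjugation.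

Step 13
Reactants: 20 (2R,3S,5S)-5-[(tert-butyldimethylsilyl)oxy]-2-(3-{[tert-butyl(diphenyl)silyl]oxy}prop-1-en-2-yl)-3-ethenyl-3-methylocta-6,7-dienal
Product: 21 (3aS,4S,6S,7R,7aR)-4-[(tert-butyldimethylsilyl)oxy]-7-(3-{[tert-butyl(diphenyl)silyl]oxy}prop-1-en-2-yl)-6-ethenyl-6-methyl-3-methylidenehexahydro-1-benzofuran-2(3H)-one
Conditions: Mo(CO)6 (1.2 equiv), DMSO (10 equiv), toluene, 100 °C
Reagents that add atoms: molybdenum hexacarbonyl (CO source), [Mo].[C-]#[O+].[C-]#[O+].[C-]#[O+].[C-]#[O+].[C-]#[O+].[C-]#[O+]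
Why: Mo(0), freed of CO by DMSO, binds the aldehyde C6=O and the internal allene π-bond C7=C11 and couples them oxidatively to an oxamolybdacyclopentane (C6–C7 bond), CO then inserts into the Mo–C11 bond (C11–C12 bond) and reductive elimination closes C12–O6. The closest known reaction type is the Mo(CO)6- or Ru3(CO)12-mediated allenic hetero-Pauson–Khand cyclocarbonylation of allenyl aldehydes to bicyclic α-methylene-γ-butyrolactones. The cyclohexane closes in a 6-exo mode (C6 onto the proximal allene carbon C7, leaving C11=C13 exocyclic) and the lactone is the five-membered [2+2+1] ring completed by the carbonylative reductive elimination. C6 and C7 are set by the resident centres in a chair-like transition state with the C5 side chain, the C8 silyloxy group and the C10 vinyl group equatorial: the axial C10 methyl penalises an axial C6–O bond (1,3-diaxial) and an equatorial C7–C11 bond avoids the diaxial contacts with H5 and H9, so O6 and C11 should end up trans-diequatorial, which is the trans ring fusion of the target. Needed are reaction at the internal and not the terminal allene π-bond (the internal one gives the six-membered ring and the exocyclic methylene, the terminal one would need a seven-membered ring), inertness of the vinyl and 1,1-disubstituted alkenes (unactivated alkenes do not enter this cycloaddition) and retention of C5 (neutral medium, C5 flanked by the quaternary C10).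

Step 14
Reactants: 21 (3aS,4S,6S,7R,7aR)-4-[(tert-butyldimethylsilyl)oxy]-7-(3-{[tert-butyl(diphenyl)silyl]oxy}prop-1-en-2-yl)-6-ethenyl-6-methyl-3-methylidenehexahydro-1-benzofuran-2(3H)-one
Product: 22 (3aR,4S,6S,7R,7aR)-7-(3-{[tert-butyl(diphenyl)silyl]oxy}prop-1-en-2-yl)-6-ethenyl-4-hydroxy-6-methyl-3-methylidenehexahydro-1-benzofuran-2(3H)-one
Conditions: CSA (cat.), MeOH/CH2Cl2, 0 °C → rt
Reagents that add atoms: none
Why: Acid-catalysed methanolysis cleaves a TBS ether much faster than a TBDPS ether (selective desilylation), and methanol does not add to the methylene lactone under acid.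

Step 15
Reactants: 23 methyl (2R)-3-hydroxy-2-methylpropanoate
Product: 24 methyl (2R)-3-{[tert-butyl(diphenyl)silyl]oxy}-2-methylpropanoate
Conditions: TBDPSCl, imidazole, CH2Cl2, rt
Reagents that add atoms: tert-butyldiphenylsilyl chloride, CC(C)(C)[Si](Cl)(c1ccccc1)c1ccccc1
Why: Standard silylation of the primary alcohol of the Roche ester, which brings C2′ from the chiral pool with the same protecting group as C15.

Step 16
Reactants: 24 methyl (2R)-3-{[tert-butyl(diphenyl)silyl]oxy}-2-methylpropanoate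
Product: 25 (2R)-3-{[tert-butyl(diphenyl)silyl]oxy}-2-methylpropanoic acid
Conditions: LiOH, THF/MeOH/H2O, 0 °C → rt; then 1 M HCl
Reagents that add atoms: lithium hydroxide, [Li+].[OH-]
Why: Mild saponification, in which the carboxylate formed protects C2′ against enolisation and the silyl ether against β-elimination.

Step 17
Reactants: 22 (3aR,4S,6S,7R,7aR)-7-(3-{[tert-butyl(diphenyl)silyl]oxy}prop-1-en-2-yl)-6-ethenyl-4-hydroxy-6-methyl-3-methylidenehexahydro-1-benzofuran-2(3H)-one; 25 (2R)-3-{[tert-butyl(diphenyl)silyl]oxy}-2-methylpropanoic acid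
Product: 26 (3aR,4S,6S,7R,7aR)-7-(3-{[tert-butyl(diphenyl)silyl]oxy}prop-1-en-2-yl)-6-ethenyl-6-methyl-3-methylidene-2-oxooctahydro-1-benzofuran-4-yl (2R)-3-{[tert-butyl(diphenyl)silyl]oxy}-2-methylpropanoate
Conditions: DCC, DMAP (cat.), CH2Cl2, 0 °C → rt
Reagents that add atoms: none
Why: Steglich esterification of the equatorial C8 alcohol, run cold with catalytic DMAP to limit epimerisation at C2′ through the activated acyl species.

Step 18
Reactants: 26 (3aR,4S,6S,7R,7aR)-7-(3-{[tert-butyl(diphenyl)silyl]oxy}prop-1-en-2-yl)-6-ethenyl-6-methyl-3-methylidene-2-oxooctahydro-1-benzofuran-4-yl (2R)-3-{[tert-butyl(diphenyl)silyl]oxy}-2-methylpropanoate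
Product: 27 (3aR,4S,6S,7R,7aR)-6-ethenyl-7-(3-hydroxyprop-1-en-2-yl)-6-methyl-3-methylidene-2-oxooctahydro-1-benzofuran-4-yl (2R)-3-hydroxy-2-methylpropanoate
Conditions: HF·pyridine, pyridine, THF, 0 °C → rt
Reagents that add atoms: none
Why: Buffered fluoride cleaves both primary TBDPS ethers, and the mildly acidic medium avoids conjugate addition to the methylene lactone and acyl migration.

**Compound list**

1 | 3-(trimethylsilyl)prop-2-ynal | C[Si](C)(C)C#CC=O | starting material
2 | allenylboronic acid pinacol ester, 4,4,5,5-tetramethyl-2-(propa-1,2-dien-1-yl)-1,3,2-dioxaborolane | C=C=CB1OC(C)(C)C(C)(C)O1 | starting material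
3 | 4,4,5,5-tetramethyl-2-{[(3S)-1-(trimethylsilyl)hexa-1,5-diyn-3-yl]oxy}-1,3,2-dioxaborolane | C#CC[C@H](OB1OC(C)(C)C(C)(C)O1)C#C[Si](C)(C)C | intermediate
4 | (3S)-1-(trimethylsilyl)hexa-1,5-diyn-3-ol | C#CC[C@H](O)C#C[Si](C)(C)C | intermediate
5 | tert-butyldimethyl{[(3S)-1-(trimethylsilyl)hexa-1,5-diyn-3-yl]oxy}silane | C#CC[C@H](O[Si](C)(C)C(C)(C)C)C#C[Si](C)(C)C | intermediate
6 | [(1E,4S)-4-[(tert-butyldimethylsilyl)oxy]-2-methyl-6-(trimethylsilyl)hex-1-en-5-yn-1-yl]dimethylalane | C[Al](C)/C=C(\C)C[C@H](O[Si](C)(C)C(C)(C)C)C#C[Si](C)(C)C | intermediate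
7 | (2E,5S)-5-[(tert-butyldimethylsilyl)oxy]-3-methyl-7-(trimethylsilyl)hept-2-en-6-yn-1-ol | OC/C=C(\C)C[C@H](O[Si](C)(C)C(C)(C)C)C#C[Si](C)(C)C | intermediate
8 | (2E,5S)-5-[(tert-butyldimethylsilyl)oxy]-3-methylhept-2-en-6-yn-1-ol | OC/C=C(\C)C[C@H](O[Si](C)(C)C(C)(C)C)C#C | intermediate
9 | (2E,5S)-5-[(tert-butyldimethylsilyl)oxy]-8-(dicyclohexylamino)-3-methyloct-2-en-6-yn-1-ol | OC/C=C(\C)C[C@H](O[Si](C)(C)C(C)(C)C)C#CCN(C1CCCCC1)C1CCCCC1 | intermediate
10 | (2E,5S)-5-[(tert-butyldimethylsilyl)oxy]-3-methylocta-2,6,7-trien-1-ol | OC/C=C(\C)C[C@H](O[Si](C)(C)C(C)(C)C)C=C=C | intermediate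
11 | itaconic acid 4-methyl ester, 4-methoxy-2-methylidene-4-oxobutanoic acid | COC(=O)CC(=C)C(=O)O | starting material
12 | methyl 3-(hydroxymethyl)but-3-enoate | COC(=O)CC(=C)CO | intermediate
13 | methyl 3-({[tert-butyl(diphenyl)silyl]oxy}methyl)but-3-enoate | COC(=O)CC(=C)CO[Si](c1ccccc1)(c1ccccc1)C(C)(C)C | intermediate
14 | 3-({[tert-butyl(diphenyl)silyl]oxy}methyl)but-3-enoic acid | OC(=O)CC(=C)CO[Si](c1ccccc1)(c1ccccc1)C(C)(C)C | intermediate
15 | (2E,5S)-5-[(tert-butyldimethylsilyl)oxy]-3-methylocta-2,6,7-trien-1-yl 3-({[tert-butyl(diphenyl)silyl]oxy}methyl)but-3-enoate | C=C(CO[Si](c1ccccc1)(c1ccccc1)C(C)(C)C)CC(=O)OC/C=C(\C)C[C@H](O[Si](C)(C)C(C)(C)C)C=C=C | intermediate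
16 | E(O)-boron ketene acetal of 15 carrying the (4R,5R)-1,3-bis{[3,5-bis(trifluoromethyl)phenyl]sulfonyl}-4,5-diphenyl-1,3,2-diazaborolidin-2-yl group on oxygen | C=C(CO[Si](c1ccccc1)(c1ccccc1)C(C)(C)C)/C=C(/OB1N(S(=O)(=O)c2cc(C(F)(F)F)cc(C(F)(F)F)c2)[C@H](c2ccccc2)[C@@H](c2ccccc2)N1S(=O)(=O)c1cc(C(F)(F)F)cc(C(F)(F)F)c1)OC/C=C(\C)C[C@H](O[Si](C)(C)C(C)(C)C)C=C=C | intermediate
17 | acyloxyborane of 18 with the same (4R,5R)-diazaborolidin-2-yl group | O=C(OB1N(S(=O)(=O)c2cc(C(F)(F)F)cc(C(F)(F)F)c2)[C@H](c2ccccc2)[C@@H](c2ccccc2)N1S(=O)(=O)c1cc(C(F)(F)F)cc(C(F)(F)F)c1)[C@@H](C(=C)CO[Si](c1ccccc1)(c1ccccc1)C(C)(C)C)[C@](C)(C=C)C[C@H](O[Si](C)(C)C(C)(C)C)C=C=C | intermediate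
18 | (2R,3S,5S)-5-[(tert-butyldimethylsilyl)oxy]-2-(3-{[tert-butyl(diphenyl)silyl]oxy}prop-1-en-2-yl)-3-ethenyl-3-methylocta-6,7-dienoic acid | OC(=O)[C@@H](C(=C)CO[Si](c1ccccc1)(c1ccccc1)C(C)(C)C)[C@](C)(C=C)C[C@H](O[Si](C)(C)C(C)(C)C)C=C=C | intermediate
19 | (2R,3S,5S)-5-[(tert-butyldimethylsilyl)oxy]-2-(3-{[tert-butyl(diphenyl)silyl]oxy}prop-1-en-2-yl)-3-ethenyl-3-methylocta-6,7-dien-1-ol | OC[C@@H](C(=C)CO[Si](c1ccccc1)(c1ccccc1)C(C)(C)C)[C@](C)(C=C)C[C@H](O[Si](C)(C)C(C)(C)C)C=C=C | intermediate
20 | (2R,3S,5S)-5-[(tert-butyldimethylsilyl)oxy]-2-(3-{[tert-butyl(diphenyl)silyl]oxy}prop-1-en-2-yl)-3-ethenyl-3-methylocta-6,7-dienal | O=C[C@@H](C(=C)CO[Si](c1ccccc1)(c1ccccc1)C(C)(C)C)[C@](C)(C=C)C[C@H](O[Si](C)(C)C(C)(C)C)C=C=C | intermediate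
21 | (3aS,4S,6S,7R,7aR)-4-[(tert-butyldimethylsilyl)oxy]-7-(3-{[tert-butyl(diphenyl)silyl]oxy}prop-1-en-2-yl)-6-ethenyl-6-methyl-3-methylidenehexahydro-1-benzofuran-2(3H)-one | C=C[C@]1(C)C[C@H](O[Si](C)(C)C(C)(C)C)[C@H]2C(=C)C(=O)O[C@@H]2[C@H]1C(=C)CO[Si](c1ccccc1)(c1ccccc1)C(C)(C)C | intermediate
22 | (3aR,4S,6S,7R,7aR)-7-(3-{[tert-butyl(diphenyl)silyl]oxy}prop-1-en-2-yl)-6-ethenyl-4-hydroxy-6-methyl-3-methylidenehexahydro-1-benzofuran-2(3H)-one | C=C[C@]1(C)C[C@H](O)[C@H]2C(=C)C(=O)O[C@@H]2[C@H]1C(=C)CO[Si](c1ccccc1)(c1ccccc1)C(C)(C)C | intermediate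
23 | methyl (2R)-3-hydroxy-2-methylpropanoate, (R)-Roche ester | COC(=O)[C@H](C)CO | starting material
24 | methyl (2R)-3-{[tert-butyl(diphenyl)silyl]oxy}-2-methylpropanoate | COC(=O)[C@H](C)CO[Si](c1ccccc1)(c1ccccc1)C(C)(C)C | intermediate
25 | (2R)-3-{[tert-butyl(diphenyl)silyl]oxy}-2-methylpropanoic acid | OC(=O)[C@H](C)CO[Si](c1ccccc1)(c1ccccc1)C(C)(C)C | intermediate
26 | (3aR,4S,6S,7R,7aR)-7-(3-{[tert-butyl(diphenyl)silyl]oxy}prop-1-en-2-yl)-6-ethenyl-6-methyl-3-methylidene-2-oxooctahydro-1-benzofuran-4-yl (2R)-3-{[tert-butyl(diphenyl)silyl]oxy}-2-methylpropanoate | C=C[C@]1(C)C[C@H](OC(=O)[C@H](C)CO[Si](c3ccccc3)(c3ccccc3)C(C)(C)C)[C@H]2C(=C)C(=O)O[C@@H]2[C@H]1C(=C)CO[Si](c1ccccc1)(c1ccccc1)C(C)(C)C | intermediate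
27 | (3aR,4S,6S,7R,7aR)-6-ethenyl-7-(3-hydroxyprop-1-en-2-yl)-6-methyl-3-methylidene-2-oxooctahydro-1-benzofuran-4-yl (2R)-3-hydroxy-2-methylpropanoate (CNP0133858.1) | C=C[C@]1(C)C[C@H](OC(=O)[C@H](C)CO)[C@H]2C(=C)C(=O)O[C@@H]2[C@H]1C(=C)CO | target

**Count and risks**

Total steps: 18. Longest linear sequence: 13 (steps 1–5, 9–14, 17, 18).

Steps most likely to fail:

1. Step 13. The oxidative coupling of C=O and C=C at one metal centre prefers a syn-coplanar geometry, so ring-fusion control may be lost: a cis-fused lactone with an axial C7–C11 bond could form in place of the trans-diequatorial one. The β,γ-unsaturated aldehyde may also epimerise at C5 or decompose at 100 °C. Fallback, from 20 back to 21, with the two bonds made in separate known steps so that the ring-fusion isomers can be separated at the alcohol stage: palladium-catalysed distannylative carbocyclisation of 20 (Bu3Sn–SnBu3, [(η3-allyl)PdCl]2 cat., THF, rt; allene distannylation, then intramolecular carbonyl allylation at C7) should give after work-up the 2-[1-(tributylstannyl)ethenyl]cyclohexanol F1; iododestannylation (I2, CH2Cl2, 0 °C) gives the 2-(1-iodoethenyl)cyclohexanol F2; palladium-catalysed carbonylative lactonisation (Pd(PPh3)4 cat., CO 1 atm, Et3N, MeCN, 60 °C) closes the methylene lactone and returns to 21.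

2. Step 10. Enolisation may be incomplete or give mixed E(O)/Z(O) geometry, facial control by the controller may be weak for a rearrangement that builds a quaternary centre, and the long reaction time may let the Lewis acid strip a silyl ether. Fallback, from 15 back to 18, which replaces reagent control by separation of diastereomers (possible because C8 is already a single enantiomer): Ireland–Claisen rearrangement with achiral reagents (LDA, THF, −78 °C; TMSCl; → rt) through the E(O)-trimethylsilyl ketene acetal F3 to the trimethylsilyl ester F4; aqueous work-up should give the two anti acids, 18 and its (2S,3R,5S)-diastereomer F5, which are separated by chromatography (as methyl esters if needed), and 18 re-enters the route.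

3. Step 1. Enantiofacial discrimination may be low for a small, linear ynal, and an uncatalysed background addition may erode it further. Fallback, from 1 back to 4, by resolution instead of catalysis: zinc-mediated Barbier propargylation of 1 (propargyl bromide, Zn, THF, 0 °C) gives racemic 1-(trimethylsilyl)hexa-1,5-diyn-3-ol F6; lipase-catalysed kinetic resolution (Pseudomonas lipase, vinyl acetate, hexane) should acylate the (R)-enantiomer (silylethynyl as the large group in the empirical lipase rule) to the (3R)-acetate F7 and leave the (S)-alcohol 4, which re-enters the route.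

Further compounds
F1 | step 13 | 2-[1-(tributylstannyl)ethenyl]cyclohexanol with the ring substituents and configuration of 21 (C6 hydroxyl free) | C=C[C@]1(C)C[C@H](O[Si](C)(C)C(C)(C)C)[C@@H](C(=C)[Sn](CCCC)(CCCC)CCCC)[C@H](O)[C@H]1C(=C)CO[Si](c1ccccc1)(c1ccccc1)C(C)(C)C
F2 | step 13 | 2-(1-iodoethenyl)cyclohexanol with the ring substituents and configuration of 21 (C6 hydroxyl free) | C=C[C@]1(C)C[C@H](O[Si](C)(C)C(C)(C)C)[C@@H](C(=C)I)[C@H](O)[C@H]1C(=C)CO[Si](c1ccccc1)(c1ccccc1)C(C)(C)C
F3 | step 10 | E(O)-trimethylsilyl ketene acetal of 15 | C=C(CO[Si](c1ccccc1)(c1ccccc1)C(C)(C)C)/C=C(/O[Si](C)(C)C)OC/C=C(\C)C[C@H](O[Si](C)(C)C(C)(C)C)C=C=C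
F4 | step 10 | trimethylsilyl ester of 18 | C[Si](C)(C)OC(=O)[C@@H](C(=C)CO[Si](c1ccccc1)(c1ccccc1)C(C)(C)C)[C@](C)(C=C)C[C@H](O[Si](C)(C)C(C)(C)C)C=C=C
F5 | step 10 | (2S,3R,5S)-5-[(tert-butyldimethylsilyl)oxy]-2-(3-{[tert-butyl(diphenyl)silyl]oxy}prop-1-en-2-yl)-3-ethenyl-3-methylocta-6,7-dienoic acid | OC(=O)[C@H](C(=C)CO[Si](c1ccccc1)(c1ccccc1)C(C)(C)C)[C@@](C)(C=C)C[C@H](O[Si](C)(C)C(C)(C)C)C=C=C
F6 | step 1 | racemic 1-(trimethylsilyl)hexa-1,5-diyn-3-ol | C#CCC(O)C#C[Si](C)(C)C
F7 | step 1 | (3R)-1-(trimethylsilyl)hexa-1,5-diyn-3-yl acetate | C#CC[C@@H](OC(C)=O)C#C[Si](C)(C)C
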